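## Analysis of the target

Target 39 is a benzo[7]annulen-5-one (benzotropolone) with hydroxyls at C3, C4 and C6. Chroman A is attached through its C2 to C1 of the benzo ring and carries a 3,4,5-trihydroxybenzoate on its C3 oxygen. Chroman B is attached through its C2 to C7 of the seven-membered ring, next to the tropolone hydroxyl, and has a free C3 hydroxyl. There are four stereocentres, C2 and C3 of each chroman, all R. Within each chroman the C2 substituent and the C3 oxygen are cis; the two pairs are remote from each other and have to be set independently. The molecule has nine free phenols, a tropolone and a hindered ester, so it is sensitive to air, base and strong acid, and the benzylic C2–O1 bonds open once the ring A phenols are free. The synthesis is hard for three reasons: the cis-2,3 arrangement is the less stable one, the tropolone is unsymmetrically substituted with C9 crowded by chroman A on C1, and the polyphenol can only be unmasked at the very end. The strategy rests on the pyran ring of chroman A. Its atoms O1, C8a, C4a and C4 (a ring oxygen and a CH2 on neighbouring carbons of a 1,3,5-trioxygenated benzene ring) are the skeleton of an ortho-quinone methide. C2 and C3 are then a two-carbon unit whose cis substituents map onto a Z alkene carrying the benzo ring at one end and boron, as a stand-in for oxygen, at the other.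

## Retrosynthetic reasoning

Target 39 is traced back to its decabenzyl ether 38. No skeletal bond is cut. All phenolic and alcoholic oxygens except the tropolone hydroxyl stay masked until a single hydrogenolysis at the end, so that the pyrogallol, catechol and 1,3,5-trioxygenated rings never meet base or oxidant in free form.

In 38 the C9–O bond of an oxygen bridge between C6 and C9 is restored, which gives the 8-oxabicyclo[3.2.1]octenone 37. This turns the tropolone into the product of a cycloaddition. The forward step only has to ionise a C9–O bond that is both benzylic and allylic and remove the C6 proton.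

Cycloadduct 37 is cut at C6–C7 and C8–C9 into carbonyl ylide 36, which comes from formyl diazoketone 26, and terminal alkyne 35. The cut divides the molecule at the seven-membered ring into two halves of similar size, each with one finished chroman. Chroman B ends up on C7 provided the substituted alkyne carbon joins the enolate-like terminus of 36. The forward step has to make the carbenoid react with the aldehyde oxygen and the ylide with the alkyne.

The diazoketone and the aldehyde of 26 are recognised as the two carbons of a phthalide. The lactone carbonyl is at the acid oxidation level needed to acylate a one-carbon diazo unit (22 to 24 through 23). The lactone CH2 is a benzylic alcohol (24, 25, 26). Further back the ester is cut into alcohol 19 and acid 20, and 19 is re-closed through 18 to lactone 15. The galloyl group is put on only after saponification of the lactone, which it would not survive. The liberated acid is parked as an allyl ester during the acylation, and a silyl ether keeps the hydroxy acid from re-lactonising.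

In 15 the C3–O bond is exchanged for a C3–B bond, giving 14. Boron is the oxygen surrogate that allows the next cut. The forward oxidation migrates C3 from boron to oxygen with retention.

The pyran ring of 14 is cut at O1–C2 and C3–C4 into ortho-quinone methide 13, released from benzylic alcohol 12, and Z-alkenylboronate 9. This cut is preferred over one at the aryl–C2 bond or at C2–C3 because both stereocentres then come from one alkene geometry and two achiral partners. One step gives a ring, two bonds and two stereocentres. The forward step has to control regiochemistry, retention of alkene geometry and the face of addition.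

Boronate 9 is cut at C–B to alkyne 7 and borane 8 (formal trans-hydroboration). Alkyne 7 goes back through 6 to bromide 4 and alkyne 5 (sp–sp2 coupling). Bromide 4 goes back through 3 to 2 (exchange of methyl for benzyl ethers, so that all protecting groups fall together), and 2 to 1 at the C4–Br bond. In 1, C4 is para to the C7 oxygen, ortho to the ring CH2 and meta to the lactone carbonyl.

Alcohol 12 comes from aldehyde 11 by reduction, and 11 from 10 by benzylation of the two hydroxyls that are not both flanking and chelating the aldehyde.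

Alkyne 35 has the same cis pattern but an ethynyl group on C2. An alkynyl group does not polarise an alkene enough for the cycloaddition used for chroman A, so 35 is cut differently. Removal of the benzyl and silyl groups leads through 34 to 33. The C4–C4a bond of 33 is cut (epoxide–arene closure from 32). The O1–C2 bond of 32 is cut (ether formation with inversion from epoxy alcohol 30 and phenol 31). The erythro configuration of 30 plus one inversion gives the cis chroman. Compound 30 comes from racemic 29 by kinetic resolution, and 29 from 27 and 28.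

## Alternatives that were turned down

Alternative 1: The seven-membered ring is made from a six-membered one by inserting C6. A dihalocarbene adds to the enol double bond of silyl enol ether A2, and the siloxy-dihalocyclopropane opens with loss of halide to the ring-enlarged bromoenone A1, forming C5–C6 and C6–C7.
- For: the expansion is a dependable reaction on a simple substrate and places the future oxygen at C6 without any regiochemical question. On predictability it is stronger than both cycloadditions of the chosen route.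
- Against: A1 has no chroman and no stereocentre. C8–C9 is still saturated and the C6 bromide has to become the hydroxyl. Chroman B has to be attached at C7, which A1 does not activate. Chroman A has to be grown from the aryl bromide at C1 by joining an sp2 carbon to a stereogenic sp3 carbon.
- Comparison: all four stereocentres remain open after the key step and the sequence becomes long and linear. The chosen strategy gives up the reliability of the ring expansion for a key step that makes a ring and two stereocentres at once, and for an end-game that joins two finished halves.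

Alternative 2: The tropolone ring is cut at C6–C7 and C8–C9. Rh2(OAc)4 turns formyl diazoketone A4 into a cyclic carbonyl ylide that adds across ethynylchroman A5 to give the oxygen-bridged cycloadduct A3.
- For: A3, A4 and A5 are identical with 37, 26 and 35, because the chosen route uses this union for its end-game. As a fragment coupling it is more convergent than the chosen key step, and it is a known reaction type.
- Against: as the idea that carries the synthesis it leaves open where the two cis chromans come from. A4 needs a cis-flavan-3-ol whose C2 sits on a penta-substituted, ortho-flanked arene. Built by the usual dihydroxylation, cyclisation and C3 inversion, that half alone would cost about as many steps as the whole approach to 26 here. All strategic risk also sits at the last C–C bond formation.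
- Comparison: the chosen strategy keeps this cycloaddition as a subordinate step and adds a one-step, stereospecific construction of chroman A. The price is that its own key step is unproven.

Alternative 3: The ring is cut at C8=C9. A ruthenium alkylidene (second-generation Hoveyda–Grubbs catalyst, (H2IMes)Cl2Ru=CH(2-iPrO-C6H4)) joins the styrene vinyl group and the C7 vinyl group of diene A7 to give dihydrobenzoannulenone A6.
- For: metathesis to a benzo-fused seven-membered ring is dependable, and the positions of chroman B (C7) and oxygen (C6) are fixed by construction. On the regiochemistry of the tropolone substituents this is stronger than a cycloaddition.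
- Against: A7 has to be assembled linearly. It has two extra stereocentres (C6, C7) that are carried as mixtures and destroyed later, and its bond from C7 to chroman B joins two stereogenic sp3 carbons. A6 still has to be dehydrogenated across C6–C7 in the presence of electron-rich rings. The aryl chloride at C1 leaves chroman A unsolved.
- Comparison: more steps after the key step and less convergence. The chosen strategy sets the stereocentres of chroman A early and reaches the tropolone oxidation level directly from the cycloadduct.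

Key step: step 9

Remark: the enantiomer of the catalyst in step 9 is fixed by a first screen for the sense of induction; 37 should form as two bridge diastereomers that both give 38, and one is drawn.

## Route

Step 1
Reactants: 1 meconin (6,7-dimethoxyisobenzofuran-1(3H)-one)
Product: 2 4-bromo-6,7-dimethoxyisobenzofuran-1(3H)-one
Conditions: Br2 (1.1 equiv), AcOH, rt to 40 °C
Reagents that add atoms: bromine, BrBr
Why: Electrophilic aromatic bromination; C4 is para to the C7 methoxy group, ortho to the ring CH2 and meta to the lactone carbonyl, whereas C5 is para to the carbonyl-bearing carbon, so substitution should go to C4.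

Step 2
Reactants: 2 4-bromo-6,7-dimethoxyisobenzofuran-1(3H)-one
Product: 3 4-bromo-6,7-dihydroxyisobenzofuran-1(3H)-one
Conditions: BBr3 (3 equiv), CH2Cl2, −78 °C to rt; then H2O
Reagents that add atoms: none
Why: Lewis acid cleavage of aryl methyl ethers; should the benzylic lactone C–O bond be touched, the hydroxy acid re-closes on aqueous work-up.

Step 3
Reactants: 3 4-bromo-6,7-dihydroxyisobenzofuran-1(3H)-one
Product: 4 6,7-bis(benzyloxy)-4-bromoisobenzofuran-1(3H)-one
Conditions: BnBr (2.4 equiv), K2CO3, DMF, 60 °C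
Reagents that add atoms: benzyl bromide, BrCc1ccccc1
Why: Williamson ether synthesis; warming is needed for the hydroxyl that is hydrogen-bonded to the lactone carbonyl.

Step 4
Reactants: 4 6,7-bis(benzyloxy)-4-bromoisobenzofuran-1(3H)-one; 5 ethynyltrimethylsilane
Product: 6 6,7-bis(benzyloxy)-4-[(trimethylsilyl)ethynyl]isobenzofuran-1(3H)-one
Conditions: PdCl2(PPh3)2 (3 mol%), CuI (6 mol%), Et3N, DMF, 70 °C
Reagents that add atoms: none
Why: Sonogashira coupling; zerovalent palladium inserts into the C–Br bond and the copper acetylide transfers the alkynyl group, and the lactone is inert.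

Step 5
Reactants: 6 6,7-bis(benzyloxy)-4-[(trimethylsilyl)ethynyl]isobenzofuran-1(3H)-one
Product: 7 6,7-bis(benzyloxy)-4-ethynylisobenzofuran-1(3H)-one
Conditions: K2CO3 (0.2 equiv), MeOH/THF, 0 °C to rt
Reagents that add atoms: none
Why: Methoxide-mediated protodesilylation of the alkynylsilane; any methanolysis of the lactone is reversible and favours the phthalide.

Step 6
Reactants: 7 6,7-bis(benzyloxy)-4-ethynylisobenzofuran-1(3H)-one; 8 pinacolborane
Product: 9 6,7-bis(benzyloxy)-4-[(Z)-2-(4,4,5,5-tetramethyl-1,3,2-dioxaborolan-2-yl)ethenyl]isobenzofuran-1(3H)-one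
Conditions: [Rh(cod)Cl]2 (1.5 mol%), P(iPr)3 (6 mol%), Et3N, cyclohexane (a little THF for solubility), rt, dark
Reagents that add atoms: none
Why: Rhodium-catalysed formal trans-hydroboration of a terminal alkyne; a rhodium vinylidene formed by 1,2-hydrogen shift places boron on the terminal carbon cis to the aryl group, giving the Z alkenylboronate, and esters are tolerated.

Step 7
Reactants: 10 2,4,6-trihydroxybenzaldehyde
Product: 11 2,4-bis(benzyloxy)-6-hydroxybenzaldehyde
Conditions: BnBr (2.05 equiv), K2CO3 (2.1 equiv), DMF, 0 °C to rt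
Reagents that add atoms: benzyl bromide, BrCc1ccccc1
Why: Williamson ether synthesis; the para hydroxyl and one ortho hydroxyl are alkylated, while the remaining ortho hydroxyl is held in a hydrogen bond to the aldehyde and should stay free.

Step 8
Reactants: 11 2,4-bis(benzyloxy)-6-hydroxybenzaldehyde
Product: 12 3,5-bis(benzyloxy)-2-(hydroxymethyl)phenol
Conditions: NaBH4 (1.0 equiv), THF/MeOH, 0 °C, short reaction time; sat. NH4Cl
Reagents that add atoms: none
Why: Hydride reduction of the aldehyde; low temperature and a non-acidic quench avoid premature quinone methide formation and over-reduction to the methyl compound.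

Step 9
Reactants: 12 3,5-bis(benzyloxy)-2-(hydroxymethyl)phenol; 9 6,7-bis(benzyloxy)-4-[(Z)-2-(4,4,5,5-tetramethyl-1,3,2-dioxaborolan-2-yl)ethenyl]isobenzofuran-1(3H)-one
Product: 14 6,7-bis(benzyloxy)-4-[(2S,3R)-5,7-bis(benzyloxy)-3-(4,4,5,5-tetramethyl-1,3,2-dioxaborolan-2-yl)chroman-2-yl]isobenzofuran-1(3H)-one, via ortho-quinone methide 13 (not isolated)
Conditions: 3,3'-bis(2,4,6-triisopropylphenyl)-1,1'-binaphthalene-2,2'-diyl hydrogen phosphate (10 mol%, enantiomer that gives (2S,3R)-14), 5 Å MS, PhCF3, 0 °C, 12 (2 equiv) added slowly to 9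
Reagents that add atoms: none
Why: Proposed new method: the chiral acid protonates the benzylic hydroxyl of 12 and releases water to give ortho-quinone methide 13, which stays hydrogen-bonded to the phosphate as a chiral contact pair; the closest known reaction type is the Brønsted acid-catalysed inverse-electron-demand hetero-Diels–Alder reaction of ortho-quinone methides made in situ with styrenes to give 2-arylchromans, and the known diol-catalysed conjugate addition of alkenylboronates to ortho-quinone methides shows that the boron-bearing carbon is the one that attacks the methide carbon. The alkene of 9 adds across the C=C–C=O unit of 13 in an asynchronous concerted [4+2] in which C3–C4 formation (boron-bearing carbon to the exocyclic CH2) runs ahead and the developing benzylic cation, stabilised by the para benzyloxy group and the adjacent C–B bond, is captured by the carbonyl oxygen (O1–C2). The pyran ring is therefore closed by cycloaddition, both ring bonds in one step, and re-aromatisation of ring A drives it. C2 and C3 are set together: their cis relationship follows from suprafacial addition to the Z alkene, and their absolute configuration from the face of 13 that the phosphate leaves open. The step needs regiochemistry, which the styrene polarisation secures; retention of alkene geometry, which holds only while ring closure is faster than bond rotation or loss of boron from the cationic intermediate; and facial control, which is the unproven element and rests on the bulky 3,3'-aryl groups of the catalyst and the ortho-substituted aryl group of 9. Slow addition keeps 13 dilute so that it is trapped by 9 and not by a second molecule of 12.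

Step 10
Reactants: 14 6,7-bis(benzyloxy)-4-[(2S,3R)-5,7-bis(benzyloxy)-3-(4,4,5,5-tetramethyl-1,3,2-dioxaborolan-2-yl)chroman-2-yl]isobenzofuran-1(3H)-one
Product: 15 6,7-bis(benzyloxy)-4-[(2R,3R)-5,7-bis(benzyloxy)-3-hydroxychroman-2-yl]isobenzofuran-1(3H)-one
Conditions: NaBO3·4H2O (5 equiv), THF/H2O 1:1, rt
Reagents that add atoms: sodium perborate tetrahydrate, [Na+].[Na+].O[B-]1(O)OO[B-](O)(O)OO1
Why: Oxidation of the C–B bond by 1,2-migration of C3 from boron to oxygen with retention, so the cis relationship is kept (the descriptor at C2 changes only through the priority rules); perborate is mild enough for the lactone.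

Step 11
Reactants: 15 6,7-bis(benzyloxy)-4-[(2R,3R)-5,7-bis(benzyloxy)-3-hydroxychroman-2-yl]isobenzofuran-1(3H)-one
Product: 18 2,3-bis(benzyloxy)-5-[(2R,3R)-5,7-bis(benzyloxy)-3-hydroxychroman-2-yl]-6-{[(tert-butyldiphenylsilyl)oxy]methyl}benzoic acid, via potassium carboxylate 16 (not isolated), via silyl ester 17 (not isolated)
Conditions: KOH (3 equiv), THF/MeOH/H2O, 45 °C; evaporate; t-BuPh2SiCl (2.5 equiv), imidazole, DMF, 0 °C to rt; then K2CO3, MeOH/H2O, rt; AcOH to pH 5
Reagents that add atoms: potassium hydroxide, [K+].[OH-]; tert-butyl(chloro)diphenylsilane, CC(C)(C)[Si](Cl)(c1ccccc1)c1ccccc1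
Why: Saponification of the phthalide followed by silylation of the carboxylate salt before any acidification, which prevents re-lactonisation; the bulky silyl chloride takes the primary benzylic hydroxyl and not the hindered axial C3 hydroxyl, and the silyl ester is cleaved selectively by mild aqueous base.

Step 12
Reactants: 18 2,3-bis(benzyloxy)-5-[(2R,3R)-5,7-bis(benzyloxy)-3-hydroxychroman-2-yl]-6-{[(tert-butyldiphenylsilyl)oxy]methyl}benzoic acid
Product: 19 allyl 2,3-bis(benzyloxy)-5-[(2R,3R)-5,7-bis(benzyloxy)-3-hydroxychroman-2-yl]-6-{[(tert-butyldiphenylsilyl)oxy]methyl}benzoate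
Conditions: allyl bromide (1.5 equiv), KHCO3, DMF, rt
Reagents that add atoms: allyl bromide, C=CCBr
Why: SN2 alkylation of the carboxylate; it is insensitive to the steric hindrance of the 2,6-disubstituted acid and leaves the secondary alcohol untouched.

Step 13
Reactants: 19 allyl 2,3-bis(benzyloxy)-5-[(2R,3R)-5,7-bis(benzyloxy)-3-hydroxychroman-2-yl]-6-{[(tert-butyldiphenylsilyl)oxy]methyl}benzoate; 20 3,4,5-tris(benzyloxy)benzoic acid
Product: 21 allyl 2,3-bis(benzyloxy)-5-[(2R,3R)-5,7-bis(benzyloxy)-3-{[3,4,5-tris(benzyloxy)benzoyl]oxy}chroman-2-yl]-6-{[(tert-butyldiphenylsilyl)oxy]methyl}benzoate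
Conditions: 1-ethyl-3-(3-dimethylaminopropyl)carbodiimide hydrochloride (2 equiv), 4-(dimethylamino)pyridine (1 equiv), CH2Cl2, rt
Reagents that add atoms: none
Why: Steglich esterification; acyl transfer through the acylpyridinium ion is the standard way to acylate the hindered axial C3 hydroxyl of cis-flavan-3-ols, and C3 is not touched.

Step 14
Reactants: 21 allyl 2,3-bis(benzyloxy)-5-[(2R,3R)-5,7-bis(benzyloxy)-3-{[3,4,5-tris(benzyloxy)benzoyl]oxy}chroman-2-yl]-6-{[(tert-butyldiphenylsilyl)oxy]methyl}benzoate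
Product: 22 2,3-bis(benzyloxy)-5-[(2R,3R)-5,7-bis(benzyloxy)-3-{[3,4,5-tris(benzyloxy)benzoyl]oxy}chroman-2-yl]-6-{[(tert-butyldiphenylsilyl)oxy]methyl}benzoic acid
Conditions: Pd(PPh3)4 (5 mol%), morpholine (5 equiv), THF, rt
Reagents that add atoms: none
Why: Tsuji–Trost deallylation; zerovalent palladium ionises the allyl ester to a π-allyl complex that morpholine captures, under neutral conditions that spare the gallate, the silyl ether and the benzyl ethers.

Step 15
Reactants: 22 2,3-bis(benzyloxy)-5-[(2R,3R)-5,7-bis(benzyloxy)-3-{[3,4,5-tris(benzyloxy)benzoyl]oxy}chroman-2-yl]-6-{[(tert-butyldiphenylsilyl)oxy]methyl}benzoic acid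
Product: 24 (2R,3R)-5,7-bis(benzyloxy)-2-[4,5-bis(benzyloxy)-2-{[(tert-butyldiphenylsilyl)oxy]methyl}-3-(2-diazoacetyl)phenyl]chroman-3-yl 3,4,5-tris(benzyloxy)benzoate, via acid chloride 23 (not isolated)
Conditions: 1-chloro-N,N,2-trimethylprop-1-en-1-amine (1.2 equiv), CH2Cl2, 0 °C; then CH2N2 (4 equiv), Et2O, 0 °C
Reagents that add atoms: diazomethane, C=[N+]=[N-]
Why: Acylation of diazomethane by an acid chloride (first stage of the Arndt–Eistert sequence); the neutral chloroenamine makes the hindered acid chloride without HCl, and excess diazomethane removes the HCl set free in the acylation, and the bulky silyl ether should not lactonise onto the acid chloride at 0 °C.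

Step 16
Reactants: 24 (2R,3R)-5,7-bis(benzyloxy)-2-[4,5-bis(benzyloxy)-2-{[(tert-butyldiphenylsilyl)oxy]methyl}-3-(2-diazoacetyl)phenyl]chroman-3-yl 3,4,5-tris(benzyloxy)benzoate
Product: 25 (2R,3R)-5,7-bis(benzyloxy)-2-[4,5-bis(benzyloxy)-3-(2-diazoacetyl)-2-(hydroxymethyl)phenyl]chroman-3-yl 3,4,5-tris(benzyloxy)benzoate
Conditions: Bu4NF (1.5 equiv), AcOH (1.5 equiv), THF, 0 °C to rt
Reagents that add atoms: none
Why: Fluoride-mediated desilylation, buffered so that neither the gallate nor the diazoketone is attacked; with a ketone in place of the acid the freed alcohol can no longer lactonise.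

Step 17
Reactants: 25 (2R,3R)-5,7-bis(benzyloxy)-2-[4,5-bis(benzyloxy)-3-(2-diazoacetyl)-2-(hydroxymethyl)phenyl]chroman-3-yl 3,4,5-tris(benzyloxy)benzoate
Product: 26 (2R,3R)-5,7-bis(benzyloxy)-2-[4,5-bis(benzyloxy)-3-(2-diazoacetyl)-2-formylphenyl]chroman-3-yl 3,4,5-tris(benzyloxy)benzoate
Conditions: Dess–Martin periodinane (1.3 equiv), NaHCO3, CH2Cl2, 0 °C to rt; used at once
Reagents that add atoms: none
Why: Dess–Martin oxidation of the benzylic alcohol; the buffered, non-basic conditions are tolerated by diazoketones, and the C3 oxygen is already acylated so no lactol can form with the new aldehyde.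

Step 18
Reactants: 27 acrolein; 28 ethynyltriisopropylsilane
Product: 29 racemic 5-(triisopropylsilyl)pent-1-en-4-yn-3-ol
Conditions: 28, n-BuLi (1.05 equiv), THF, −78 °C; then 27; aq. NH4Cl
Reagents that add atoms: none
Why: 1,2-Addition of a lithium acetylide to an enal, which is the normal course for this hard nucleophile at low temperature.

Step 19
Reactants: 29 racemic 5-(triisopropylsilyl)pent-1-en-4-yn-3-ol
Product: 30 (1S)-1-[(2R)-oxiran-2-yl]-3-(triisopropylsilyl)prop-2-yn-1-ol
Conditions: Ti(OiPr)4 (1.0 equiv), L-(+)-diisopropyl tartrate (1.2 equiv), t-BuOOH (0.45 equiv), 4 Å MS, CH2Cl2, −20 °C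
Reagents that add atoms: tert-butyl hydroperoxide, CC(C)(C)OO
Why: Sharpless kinetic resolution of a secondary allylic alcohol; with the L-tartrate the (R) alcohol is the fast-reacting enantiomer and is epoxidised on the face that gives the erythro epoxy alcohol, so both stereocentres of 30 are set by the catalyst, and the (S) alcohol is left behind.

Step 20
Reactants: 30 (1S)-1-[(2R)-oxiran-2-yl]-3-(triisopropylsilyl)prop-2-yn-1-ol; 31 3,5-bis(benzyloxy)phenol
Product: 32 (2R)-2-[(1R)-1-[3,5-bis(benzyloxy)phenoxy]-3-(triisopropylsilyl)prop-2-yn-1-yl]oxirane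
Conditions: PPh3 (1.3 equiv), diisopropyl azodicarboxylate (1.3 equiv), toluene, 0 °C to rt
Reagents that add atoms: none
Why: Mitsunobu etherification; the phenoxide displaces the activated propargylic oxygen by SN2 with inversion, which turns the erythro relationship into the threo one required for the cis chroman, and the epoxide is not involved.

Step 21
Reactants: 32 (2R)-2-[(1R)-1-[3,5-bis(benzyloxy)phenoxy]-3-(triisopropylsilyl)prop-2-yn-1-yl]oxirane
Product: 33 (2R,3R)-5,7-bis(benzyloxy)-2-[(triisopropylsilyl)ethynyl]chroman-3-ol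
Conditions: BF3·OEt2 (0.3 equiv), CH2Cl2, −78 to −30 °C
Reagents that add atoms: none
Why: Intramolecular Friedel–Crafts epoxide–arene alkylation; the electron-rich ring attacks the terminal epoxide carbon through its position ortho to the ether oxygen (6-endo), so C4–C4a is formed without touching either stereocentre, and the bulky silyl group keeps the alkyne out of the reaction.

Step 22
Reactants: 33 (2R,3R)-5,7-bis(benzyloxy)-2-[(triisopropylsilyl)ethynyl]chroman-3-ol
Product: 34 (2R,3R)-3,5,7-tris(benzyloxy)-2-[(triisopropylsilyl)ethynyl]chroman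
Conditions: NaH (1.3 equiv), BnBr (1.3 equiv), Bu4NI (cat.), THF/DMF, 0 °C to rt
Reagents that add atoms: benzyl bromide, BrCc1ccccc1
Why: Williamson ether synthesis on the secondary alkoxide; the silyl group protects the alkyne terminus from deprotonation.

Step 23
Reactants: 34 (2R,3R)-3,5,7-tris(benzyloxy)-2-[(triisopropylsilyl)ethynyl]chroman
Product: 35 (2R,3R)-3,5,7-tris(benzyloxy)-2-ethynylchroman
Conditions: Bu4NF (1.2 equiv), THF, 0 °C to rt
Reagents that add atoms: none
Why: Fluoride-mediated cleavage of the alkynyl–silicon bond; short exposure at low temperature avoids base-induced isomerisation at the propargylic C2.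

Step 24
Reactants: 26 (2R,3R)-5,7-bis(benzyloxy)-2-[4,5-bis(benzyloxy)-3-(2-diazoacetyl)-2-formylphenyl]chroman-3-yl 3,4,5-tris(benzyloxy)benzoate; 35 (2R,3R)-3,5,7-tris(benzyloxy)-2-ethynylchroman
Product: 37 (2R,3R)-5,7-bis(benzyloxy)-2-{3,4-bis(benzyloxy)-5-oxo-7-[(2R,3R)-3,5,7-tris(benzyloxy)chroman-2-yl]-6,9-dihydro-5H-6,9-epoxybenzo[7]annulen-1-yl}chroman-3-yl 3,4,5-tris(benzyloxy)benzoate, via carbonyl ylide 36 (not isolated)
Conditions: Rh2(OAc)4 (2 mol%), 35 (1.5 equiv), CH2Cl2, 40 °C, slow addition of 26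
Reagents that add atoms: none
Why: Rhodium carbenoid formation, capture by the ortho aldehyde oxygen to the six-membered carbonyl ylide 36 (a 2-benzopyrylium-4-olate) and 1,3-dipolar cycloaddition to the alkyne, a known sequence for ortho-acyl aryl diazoketones. The unsubstituted alkyne terminus should bond to the oxocarbenium-like carbon of 36 (the former aldehyde carbon, which is also the more crowded terminus) and the substituted carbon to the enolate-like carbon, which puts chroman B on C7. The bridgehead configuration is irrelevant because both bridgeheads become sp2 in step 25.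

Step 25
Reactants: 37 (2R,3R)-5,7-bis(benzyloxy)-2-{3,4-bis(benzyloxy)-5-oxo-7-[(2R,3R)-3,5,7-tris(benzyloxy)chroman-2-yl]-6,9-dihydro-5H-6,9-epoxybenzo[7]annulen-1-yl}chroman-3-yl 3,4,5-tris(benzyloxy)benzoate
Product: 38 (2R,3R)-5,7-bis(benzyloxy)-2-{3,4-bis(benzyloxy)-6-hydroxy-5-oxo-7-[(2R,3R)-3,5,7-tris(benzyloxy)chroman-2-yl]-5H-benzo[7]annulen-1-yl}chroman-3-yl 3,4,5-tris(benzyloxy)benzoate
Conditions: TsOH·H2O (0.2 equiv), CH2Cl2, rt
Reagents that add atoms: none
Why: Acid-mediated opening of the oxygen bridge; the C9–O bond ionises to a cation that is benzylic, allylic and stabilised by the para benzyloxy group, and loss of the C6 proton gives the enol, which is the tropolone.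

Step 26
Reactants: 38 (2R,3R)-5,7-bis(benzyloxy)-2-{3,4-bis(benzyloxy)-6-hydroxy-5-oxo-7-[(2R,3R)-3,5,7-tris(benzyloxy)chroman-2-yl]-5H-benzo[7]annulen-1-yl}chroman-3-yl 3,4,5-tris(benzyloxy)benzoate
Product: 39 (2R,3R)-5,7-dihydroxy-2-{3,4,6-trihydroxy-5-oxo-7-[(2R,3R)-3,5,7-trihydroxychroman-2-yl]-5H-benzo[7]annulen-1-yl}chroman-3-yl 3,4,5-trihydroxybenzoate (CNP0217128.1)
Conditions: H2 (1 atm), Pd(OH)2/C, THF/MeOH, rt, degassed solvents
Reagents that add atoms: none
Why: Hydrogenolysis of all ten benzyl ethers in one operation, the usual final step for benzylated flavan-3-ol gallates; the ester, the four stereocentres and the tropolone should survive under neutral conditions.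

## Compound list

1 | meconin (6,7-dimethoxyisobenzofuran-1(3H)-one) | COc1ccc2COC(=O)c2c1OC | starting material
2 | 4-bromo-6,7-dimethoxyisobenzofuran-1(3H)-one | COc1cc(Br)c2COC(=O)c2c1OC | intermediate
3 | 4-bromo-6,7-dihydroxyisobenzofuran-1(3H)-one | Oc1cc(Br)c2COC(=O)c2c1O | intermediate
4 | 6,7-bis(benzyloxy)-4-bromoisobenzofuran-1(3H)-one | O=C1OCc2c(Br)cc(OCc3ccccc3)c(OCc3ccccc3)c12 | intermediate
5 | ethynyltrimethylsilane | C#C[Si](C)(C)C | starting material
6 | 6,7-bis(benzyloxy)-4-[(trimethylsilyl)ethynyl]isobenzofuran-1(3H)-one | C[Si](C)(C)C#Cc1cc(OCc2ccccc2)c(OCc2ccccc2)c2C(=O)OCc12 | intermediate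
7 | 6,7-bis(benzyloxy)-4-ethynylisobenzofuran-1(3H)-one | C#Cc1cc(OCc2ccccc2)c(OCc2ccccc2)c2C(=O)OCc12 | intermediate
8 | pinacolborane | CC1(C)OBOC1(C)C | starting material
9 | 6,7-bis(benzyloxy)-4-[(Z)-2-(4,4,5,5-tetramethyl-1,3,2-dioxaborolan-2-yl)ethenyl]isobenzofuran-1(3H)-one | CC1(C)OB(/C=C\c2cc(OCc3ccccc3)c(OCc3ccccc3)c3C(=O)OCc23)OC1(C)C | intermediate
10 | 2,4,6-trihydroxybenzaldehyde | O=Cc1c(O)cc(O)cc1O | starting material
11 | 2,4-bis(benzyloxy)-6-hydroxybenzaldehyde | O=Cc1c(O)cc(OCc2ccccc2)cc1OCc1ccccc1 | intermediate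
12 | 3,5-bis(benzyloxy)-2-(hydroxymethyl)phenol | OCc1c(O)cc(OCc2ccccc2)cc1OCc1ccccc1 | intermediate
13 | 3,5-bis(benzyloxy)-6-methylidenecyclohexa-2,4-dien-1-one (ortho-quinone methide, formed in the flask) | C=C1C(=O)C=C(OCc2ccccc2)C=C1OCc1ccccc1 | intermediate
14 | 6,7-bis(benzyloxy)-4-[(2S,3R)-5,7-bis(benzyloxy)-3-(4,4,5,5-tetramethyl-1,3,2-dioxaborolan-2-yl)chroman-2-yl]isobenzofuran-1(3H)-one | CC1(C)OB([C@@H]2Cc3c(OCc4ccccc4)cc(OCc4ccccc4)cc3O[C@@H]2c2cc(OCc3ccccc3)c(OCc3ccccc3)c3C(=O)OCc23)OC1(C)C | intermediate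
15 | 6,7-bis(benzyloxy)-4-[(2R,3R)-5,7-bis(benzyloxy)-3-hydroxychroman-2-yl]isobenzofuran-1(3H)-one | O[C@@H]1Cc2c(OCc3ccccc3)cc(OCc3ccccc3)cc2O[C@@H]1c1cc(OCc2ccccc2)c(OCc2ccccc2)c2C(=O)OCc12 | intermediate
16 | potassium 2,3-bis(benzyloxy)-5-[(2R,3R)-5,7-bis(benzyloxy)-3-hydroxychroman-2-yl]-6-(hydroxymethyl)benzoate (formed in the flask) | [K+].[O-]C(=O)c1c(OCc2ccccc2)c(OCc2ccccc2)cc([C@H]2Oc3cc(OCc4ccccc4)cc(OCc4ccccc4)c3C[C@H]2O)c1CO | intermediate
17 | tert-butyldiphenylsilyl 2,3-bis(benzyloxy)-5-[(2R,3R)-5,7-bis(benzyloxy)-3-hydroxychroman-2-yl]-6-{[(tert-butyldiphenylsilyl)oxy]methyl}benzoate (formed in the flask) | CC(C)(C)[Si](OC(=O)c1c(OCc2ccccc2)c(OCc2ccccc2)cc([C@H]2Oc3cc(OCc4ccccc4)cc(OCc4ccccc4)c3C[C@H]2O)c1CO[Si](c1ccccc1)(c1ccccc1)C(C)(C)C)(c1ccccc1)c1ccccc1 | intermediate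
18 | 2,3-bis(benzyloxy)-5-[(2R,3R)-5,7-bis(benzyloxy)-3-hydroxychroman-2-yl]-6-{[(tert-butyldiphenylsilyl)oxy]methyl}benzoic acid | OC(=O)c1c(OCc2ccccc2)c(OCc2ccccc2)cc([C@H]2Oc3cc(OCc4ccccc4)cc(OCc4ccccc4)c3C[C@H]2O)c1CO[Si](c1ccccc1)(c1ccccc1)C(C)(C)C | intermediate
19 | allyl 2,3-bis(benzyloxy)-5-[(2R,3R)-5,7-bis(benzyloxy)-3-hydroxychroman-2-yl]-6-{[(tert-butyldiphenylsilyl)oxy]methyl}benzoate | C=CCOC(=O)c1c(OCc2ccccc2)c(OCc2ccccc2)cc([C@H]2Oc3cc(OCc4ccccc4)cc(OCc4ccccc4)c3C[C@H]2O)c1CO[Si](c1ccccc1)(c1ccccc1)C(C)(C)C | intermediate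
20 | 3,4,5-tris(benzyloxy)benzoic acid | OC(=O)c1cc(OCc2ccccc2)c(OCc2ccccc2)c(OCc2ccccc2)c1 | starting material
21 | allyl 2,3-bis(benzyloxy)-5-[(2R,3R)-5,7-bis(benzyloxy)-3-{[3,4,5-tris(benzyloxy)benzoyl]oxy}chroman-2-yl]-6-{[(tert-butyldiphenylsilyl)oxy]methyl}benzoate | C=CCOC(=O)c1c(OCc2ccccc2)c(OCc2ccccc2)cc([C@H]2Oc3cc(OCc4ccccc4)cc(OCc4ccccc4)c3C[C@H]2OC(=O)c2cc(OCc3ccccc3)c(OCc3ccccc3)c(OCc3ccccc3)c2)c1CO[Si](c1ccccc1)(c1ccccc1)C(C)(C)C | intermediate
22 | 2,3-bis(benzyloxy)-5-[(2R,3R)-5,7-bis(benzyloxy)-3-{[3,4,5-tris(benzyloxy)benzoyl]oxy}chroman-2-yl]-6-{[(tert-butyldiphenylsilyl)oxy]methyl}benzoic acid | OC(=O)c1c(OCc2ccccc2)c(OCc2ccccc2)cc([C@H]2Oc3cc(OCc4ccccc4)cc(OCc4ccccc4)c3C[C@H]2OC(=O)c2cc(OCc3ccccc3)c(OCc3ccccc3)c(OCc3ccccc3)c2)c1CO[Si](c1ccccc1)(c1ccccc1)C(C)(C)C | intermediate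
23 | 2,3-bis(benzyloxy)-5-[(2R,3R)-5,7-bis(benzyloxy)-3-{[3,4,5-tris(benzyloxy)benzoyl]oxy}chroman-2-yl]-6-{[(tert-butyldiphenylsilyl)oxy]methyl}benzoyl chloride (formed in the flask) | ClC(=O)c1c(OCc2ccccc2)c(OCc2ccccc2)cc([C@H]2Oc3cc(OCc4ccccc4)cc(OCc4ccccc4)c3C[C@H]2OC(=O)c2cc(OCc3ccccc3)c(OCc3ccccc3)c(OCc3ccccc3)c2)c1CO[Si](c1ccccc1)(c1ccccc1)C(C)(C)C | intermediate
24 | (2R,3R)-5,7-bis(benzyloxy)-2-[4,5-bis(benzyloxy)-2-{[(tert-butyldiphenylsilyl)oxy]methyl}-3-(2-diazoacetyl)phenyl]chroman-3-yl 3,4,5-tris(benzyloxy)benzoate | [N-]=[N+]=CC(=O)c1c(OCc2ccccc2)c(OCc2ccccc2)cc([C@H]2Oc3cc(OCc4ccccc4)cc(OCc4ccccc4)c3C[C@H]2OC(=O)c2cc(OCc3ccccc3)c(OCc3ccccc3)c(OCc3ccccc3)c2)c1CO[Si](c1ccccc1)(c1ccccc1)C(C)(C)C | intermediate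
25 | (2R,3R)-5,7-bis(benzyloxy)-2-[4,5-bis(benzyloxy)-3-(2-diazoacetyl)-2-(hydroxymethyl)phenyl]chroman-3-yl 3,4,5-tris(benzyloxy)benzoate | [N-]=[N+]=CC(=O)c1c(OCc2ccccc2)c(OCc2ccccc2)cc([C@H]2Oc3cc(OCc4ccccc4)cc(OCc4ccccc4)c3C[C@H]2OC(=O)c2cc(OCc3ccccc3)c(OCc3ccccc3)c(OCc3ccccc3)c2)c1CO | intermediate
26 | (2R,3R)-5,7-bis(benzyloxy)-2-[4,5-bis(benzyloxy)-3-(2-diazoacetyl)-2-formylphenyl]chroman-3-yl 3,4,5-tris(benzyloxy)benzoate | [N-]=[N+]=CC(=O)c1c(OCc2ccccc2)c(OCc2ccccc2)cc([C@H]2Oc3cc(OCc4ccccc4)cc(OCc4ccccc4)c3C[C@H]2OC(=O)c2cc(OCc3ccccc3)c(OCc3ccccc3)c(OCc3ccccc3)c2)c1C=O | intermediate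
27 | acrolein | C=CC=O | starting material
28 | ethynyltriisopropylsilane | C#C[Si](C(C)C)(C(C)C)C(C)C | starting material
29 | racemic 5-(triisopropylsilyl)pent-1-en-4-yn-3-ol | C=CC(O)C#C[Si](C(C)C)(C(C)C)C(C)C | intermediate
30 | (1S)-1-[(2R)-oxiran-2-yl]-3-(triisopropylsilyl)prop-2-yn-1-ol | O[C@@H](C#C[Si](C(C)C)(C(C)C)C(C)C)[C@H]1CO1 | intermediate
31 | 3,5-bis(benzyloxy)phenol | Oc1cc(OCc2ccccc2)cc(OCc2ccccc2)c1 | starting material
32 | (2R)-2-[(1R)-1-[3,5-bis(benzyloxy)phenoxy]-3-(triisopropylsilyl)prop-2-yn-1-yl]oxirane | CC(C)[Si](C(C)C)(C(C)C)C#C[C@@H](Oc1cc(OCc2ccccc2)cc(OCc2ccccc2)c1)[C@H]1CO1 | intermediate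
33 | (2R,3R)-5,7-bis(benzyloxy)-2-[(triisopropylsilyl)ethynyl]chroman-3-ol | CC(C)[Si](C(C)C)(C(C)C)C#C[C@H]1Oc2cc(OCc3ccccc3)cc(OCc3ccccc3)c2C[C@H]1O | intermediate
34 | (2R,3R)-3,5,7-tris(benzyloxy)-2-[(triisopropylsilyl)ethynyl]chroman | CC(C)[Si](C(C)C)(C(C)C)C#C[C@H]1Oc2cc(OCc3ccccc3)cc(OCc3ccccc3)c2C[C@H]1OCc1ccccc1 | intermediate
35 | (2R,3R)-3,5,7-tris(benzyloxy)-2-ethynylchroman | C#C[C@H]1Oc2cc(OCc3ccccc3)cc(OCc3ccccc3)c2C[C@H]1OCc1ccccc1 | intermediate
36 | 5,6-bis(benzyloxy)-8-[(2R,3R)-5,7-bis(benzyloxy)-3-{[3,4,5-tris(benzyloxy)benzoyl]oxy}chroman-2-yl]-2-benzopyrylium-4-olate (carbonyl ylide, formed in the flask) | [O-]c1c[o+]cc2c([C@H]3Oc4cc(OCc5ccccc5)cc(OCc5ccccc5)c4C[C@H]3OC(=O)c3cc(OCc4ccccc4)c(OCc4ccccc4)c(OCc4ccccc4)c3)cc(OCc3ccccc3)c(OCc3ccccc3)c12 | intermediate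
37 | (2R,3R)-5,7-bis(benzyloxy)-2-{3,4-bis(benzyloxy)-5-oxo-7-[(2R,3R)-3,5,7-tris(benzyloxy)chroman-2-yl]-6,9-dihydro-5H-6,9-epoxybenzo[7]annulen-1-yl}chroman-3-yl 3,4,5-tris(benzyloxy)benzoate (one of two bridge diastereomers drawn) | O=C1c2c(OCc3ccccc3)c(OCc3ccccc3)cc([C@H]3Oc4cc(OCc5ccccc5)cc(OCc5ccccc5)c4C[C@H]3OC(=O)c3cc(OCc4ccccc4)c(OCc4ccccc4)c(OCc4ccccc4)c3)c2[C@H]2O[C@@H]1C([C@H]1Oc3cc(OCc4ccccc4)cc(OCc4ccccc4)c3C[C@H]1OCc1ccccc1)=C2 | intermediate
38 | (2R,3R)-5,7-bis(benzyloxy)-2-{3,4-bis(benzyloxy)-6-hydroxy-5-oxo-7-[(2R,3R)-3,5,7-tris(benzyloxy)chroman-2-yl]-5H-benzo[7]annulen-1-yl}chroman-3-yl 3,4,5-tris(benzyloxy)benzoate | O=C(O[C@@H]1Cc2c(OCc3ccccc3)cc(OCc3ccccc3)cc2O[C@@H]1c1cc(OCc2ccccc2)c(OCc2ccccc2)c2c(=O)c(O)c([C@H]3Oc4cc(OCc5ccccc5)cc(OCc5ccccc5)c4C[C@H]3OCc3ccccc3)ccc12)c1cc(OCc2ccccc2)c(OCc2ccccc2)c(OCc2ccccc2)c1 | intermediate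
39 | (2R,3R)-5,7-dihydroxy-2-{3,4,6-trihydroxy-5-oxo-7-[(2R,3R)-3,5,7-trihydroxychroman-2-yl]-5H-benzo[7]annulen-1-yl}chroman-3-yl 3,4,5-trihydroxybenzoate (CNP0217128.1) | O=C(O[C@@H]1Cc2c(O)cc(O)cc2O[C@@H]1c1cc(O)c(O)c2c(=O)c(O)c([C@H]3Oc4cc(O)cc(O)c4C[C@H]3O)ccc12)c1cc(O)c(O)c(O)c1 | target

## Step count and least certain steps

Total: 26 steps. Longest linear sequence: 18 steps (steps 1 to 6, 9 to 17 and 24 to 26).

Step 9 (key step). Three things are most likely to go wrong. The ortho-quinone methide may be consumed by a second molecule of the electron-rich phenol, because the alkene is only moderately nucleophilic. The cationic intermediate may lose boron or rotate before ring closure, which would erode the cis relationship or give an open-chain alkenylation product. The chiral acid may fail to differentiate the faces, since the alkene offers no hydrogen-bond donor.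

The fallback uses known flavan chemistry. It sets out from bromide 4 and phenol 31 and returns at alcohol 15.
- Bromide 4 is formylated with Pd(OAc)2, di(1-adamantyl)-n-butylphosphine, CO/H2 and tetramethylethylenediamine in toluene at 100 °C to 6,7-bis(benzyloxy)-1-oxo-1,3-dihydroisobenzofuran-4-carbaldehyde F1.
- Vinylmagnesium bromide (CH2=CHMgBr) in THF at −78 °C adds to the aldehyde and not to the lactone, giving racemic 6,7-bis(benzyloxy)-4-(1-hydroxyprop-2-en-1-yl)isobenzofuran-1(3H)-one F2.
- Sharpless kinetic resolution with Ti(OiPr)4, L-(+)-diisopropyl tartrate and t-BuOOH should give the erythro epoxy alcohol 6,7-bis(benzyloxy)-4-[(S)-hydroxy((2R)-oxiran-2-yl)methyl]isobenzofuran-1(3H)-one F3.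
- Mitsunobu reaction with 31 inverts the benzylic centre to give 6,7-bis(benzyloxy)-4-{(R)-[3,5-bis(benzyloxy)phenoxy][(2R)-oxiran-2-yl]methyl}isobenzofuran-1(3H)-one F4.
- AuCl3/AgOTf-catalysed 6-endo epoxide–arene alkylation then closes the pyran ring to the cis alcohol 15.

Step 24. The rhodium carbenoid may be intercepted by the neighbouring benzyloxy oxygen (oxonium ylide followed by 1,2-benzyl shift), and the ylide may react with itself if trapping by the hindered, unactivated alkyne is slow. The orientation of the alkyne rests on polarity and steric arguments and not on a directing group.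

The fallback avoids the metal carbenoid and generates the same ylide reversibly at low concentration. It sets out from 26 and 35 and returns at 37.
- HCl in Et2O at 0 °C converts 26 into the chloromethyl ketone (2R,3R)-5,7-bis(benzyloxy)-2-[4,5-bis(benzyloxy)-3-(2-chloroacetyl)-2-formylphenyl]chroman-3-yl 3,4,5-tris(benzyloxy)benzoate F5.
- K2CO3 in MeCN effects an intramolecular Darzens reaction to the epoxyindanone (2R,3R)-5,7-bis(benzyloxy)-2-[4,5-bis(benzyloxy)-6-oxo-1a,6a-dihydro-6H-indeno[1,2-b]oxiren-2-yl]chroman-3-yl 3,4,5-tris(benzyloxy)benzoate F6.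
- Irradiation at 350 nm, or heating in toluene, in the presence of 35 opens the oxirane C–C bond to ylide 36, which is trapped to 37.

Step 19. The selectivity of the kinetic resolution may be low, because the slender alkynyl group differs little from the vinyl group at the carbinol, which would lower the enantiomeric purity of chroman B.

The fallback takes the epoxide-bearing stereocentre from the chiral pool. It sets out from 28 and 31 and returns at 32.
- The lithium acetylide of 28 adds to (R)-2,2-dimethyl-1,3-dioxolane-4-carbaldehyde. The anti (Felkin) adduct (1S)-1-[(4R)-2,2-dimethyl-1,3-dioxolan-4-yl]-3-(triisopropylsilyl)prop-2-yn-1-ol F7 is separated.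
- Mitsunobu reaction with 31 gives (4R)-4-{(1R)-1-[3,5-bis(benzyloxy)phenoxy]-3-(triisopropylsilyl)prop-2-yn-1-yl}-2,2-dimethyl-1,3-dioxolane F8.
- Aqueous acetic acid removes the acetonide to give (2R,3R)-3-[3,5-bis(benzyloxy)phenoxy]-5-(triisopropylsilyl)pent-4-yne-1,2-diol F9.
- TsCl, Et3N and catalytic Bu2SnO give the primary sulfonate (2R,3R)-3-[3,5-bis(benzyloxy)phenoxy]-2-hydroxy-5-(triisopropylsilyl)pent-4-yn-1-yl 4-methylbenzenesulfonate F10.
- K2CO3 in MeOH closes the epoxide to 32.

Step 26. Ten hydrogenolyses on one molecule may be accompanied by partial reduction of the tropolone ring or cleavage of a benzylic C2–O1 bond, and the free polyphenol may oxidise in air during isolation.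

The fallback replaces hydrogenation by Lewis acid debenzylation. It sets out from 38 and ends at 39: BCl3 with pentamethylbenzene as cation scavenger in CH2Cl2 at −78 °C, quenched with MeOH. No new compound lies on its way.

## Further compounds

F1 | step 9 | 6,7-bis(benzyloxy)-1-oxo-1,3-dihydroisobenzofuran-4-carbaldehyde | O=Cc1cc(OCc2ccccc2)c(OCc2ccccc2)c2C(=O)OCc12
F2 | step 9 | racemic 6,7-bis(benzyloxy)-4-(1-hydroxyprop-2-en-1-yl)isobenzofuran-1(3H)-one | C=CC(O)c1cc(OCc2ccccc2)c(OCc2ccccc2)c2C(=O)OCc12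
F3 | step 9 | 6,7-bis(benzyloxy)-4-[(S)-hydroxy((2R)-oxiran-2-yl)methyl]isobenzofuran-1(3H)-one | O[C@@H](c1cc(OCc2ccccc2)c(OCc2ccccc2)c2C(=O)OCc12)[C@H]1CO1
F4 | step 9 | 6,7-bis(benzyloxy)-4-{(R)-[3,5-bis(benzyloxy)phenoxy][(2R)-oxiran-2-yl]methyl}isobenzofuran-1(3H)-one | O([C@H](c1cc(OCc2ccccc2)c(OCc2ccccc2)c2C(=O)OCc12)[C@H]1CO1)c1cc(OCc2ccccc2)cc(OCc2ccccc2)c1
F5 | step 24 | (2R,3R)-5,7-bis(benzyloxy)-2-[4,5-bis(benzyloxy)-3-(2-chloroacetyl)-2-formylphenyl]chroman-3-yl 3,4,5-tris(benzyloxy)benzoate | ClCC(=O)c1c(OCc2ccccc2)c(OCc2ccccc2)cc([C@H]2Oc3cc(OCc4ccccc4)cc(OCc4ccccc4)c3C[C@H]2OC(=O)c2cc(OCc3ccccc3)c(OCc3ccccc3)c(OCc3ccccc3)c2)c1C=O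
F6 | step 24 | (2R,3R)-5,7-bis(benzyloxy)-2-[4,5-bis(benzyloxy)-6-oxo-1a,6a-dihydro-6H-indeno[1,2-b]oxiren-2-yl]chroman-3-yl 3,4,5-tris(benzyloxy)benzoate (one epoxide face drawn) | O=C1c2c(OCc3ccccc3)c(OCc3ccccc3)cc([C@H]3Oc4cc(OCc5ccccc5)cc(OCc5ccccc5)c4C[C@H]3OC(=O)c3cc(OCc4ccccc4)c(OCc4ccccc4)c(OCc4ccccc4)c3)c2[C@H]2O[C@@H]12
F7 | step 19 | (1S)-1-[(4R)-2,2-dimethyl-1,3-dioxolan-4-yl]-3-(triisopropylsilyl)prop-2-yn-1-ol | O[C@@H](C#C[Si](C(C)C)(C(C)C)C(C)C)[C@H]1COC(C)(C)O1
F8 | step 19 | (4R)-4-{(1R)-1-[3,5-bis(benzyloxy)phenoxy]-3-(triisopropylsilyl)prop-2-yn-1-yl}-2,2-dimethyl-1,3-dioxolane | CC(C)[Si](C(C)C)(C(C)C)C#C[C@@H](Oc1cc(OCc2ccccc2)cc(OCc2ccccc2)c1)[C@H]1COC(C)(C)O1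
F9 | step 19 | (2R,3R)-3-[3,5-bis(benzyloxy)phenoxy]-5-(triisopropylsilyl)pent-4-yne-1,2-diol | CC(C)[Si](C(C)C)(C(C)C)C#C[C@@H](Oc1cc(OCc2ccccc2)cc(OCc2ccccc2)c1)[C@H](O)CO
F10 | step 19 | (2R,3R)-3-[3,5-bis(benzyloxy)phenoxy]-2-hydroxy-5-(triisopropylsilyl)pent-4-yn-1-yl 4-methylbenzenesulfonate | CC(C)[Si](C(C)C)(C(C)C)C#C[C@@H](Oc1cc(OCc2ccccc2)cc(OCc2ccccc2)c1)[C@H](O)COS(=O)(=O)c1ccc(C)cc1
F0 | step 26 | none | none
A1 | alternative 1 | 1,6-dibromo-3,4-bis(benzyloxy)-8,9-dihydrobenzo[7]annulen-5-one | O=C1C(Br)=CCCc2c(Br)cc(OCc3ccccc3)c(OCc3ccccc3)c12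
A2 | alternative 1 | {[5-bromo-7,8-bis(benzyloxy)-3,4-dihydronaphthalen-1-yl]oxy}(tert-butyl)dimethylsilane | CC(C)(C)[Si](C)(C)OC1=CCCc2c(Br)cc(OCc3ccccc3)c(OCc3ccccc3)c12
A3 | alternative 2 | oxygen-bridged cycloadduct, identical with 37 | O=C1c2c(OCc3ccccc3)c(OCc3ccccc3)cc([C@H]3Oc4cc(OCc5ccccc5)cc(OCc5ccccc5)c4C[C@H]3OC(=O)c3cc(OCc4ccccc4)c(OCc4ccccc4)c(OCc4ccccc4)c3)c2[C@H]2O[C@@H]1C([C@H]1Oc3cc(OCc4ccccc4)cc(OCc4ccccc4)c3C[C@H]1OCc1ccccc1)=C2
A4 | alternative 2 | formyl diazoketone, identical with 26 | [N-]=[N+]=CC(=O)c1c(OCc2ccccc2)c(OCc2ccccc2)cc([C@H]2Oc3cc(OCc4ccccc4)cc(OCc4ccccc4)c3C[C@H]2OC(=O)c2cc(OCc3ccccc3)c(OCc3ccccc3)c(OCc3ccccc3)c2)c1C=O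
A5 | alternative 2 | (2R,3R)-3,5,7-tris(benzyloxy)-2-ethynylchroman, identical with 35 | C#C[C@H]1Oc2cc(OCc3ccccc3)cc(OCc3ccccc3)c2C[C@H]1OCc1ccccc1
A6 | alternative 3 | 3,4,6-tris(benzyloxy)-1-chloro-7-[(2R,3R)-3,5,7-tris(benzyloxy)chroman-2-yl]-6,7-dihydro-5H-benzo[7]annulen-5-one | O=C1c2c(OCc3ccccc3)c(OCc3ccccc3)cc(Cl)c2C=CC([C@H]2Oc3cc(OCc4ccccc4)cc(OCc4ccccc4)c3C[C@H]2OCc2ccccc2)C1OCc1ccccc1
A7 | alternative 3 | 2-(benzyloxy)-1-[2,3-bis(benzyloxy)-5-chloro-6-ethenylphenyl]-3-[(2R,3R)-3,5,7-tris(benzyloxy)chroman-2-yl]pent-4-en-1-one | C=Cc1c(Cl)cc(OCc2ccccc2)c(OCc2ccccc2)c1C(=O)C(OCc1ccccc1)C(C=C)[C@H]1Oc2cc(OCc3ccccc3)cc(OCc3ccccc3)c2C[C@H]1OCc1ccccc1
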